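**Plan**

- Numbering: ring C1 (methine), C2, C3=C4(Me), C5, C6, C7=C8(Me), C9, C10, C11=C12(Me), C13, C14; carbinol C15; side chain C16–C24. In the 14-membered ring the only stereogenic ring atom C1 sits between the exocyclic tertiary carbinol C15 and the allylic methylene C2 (next to C3=C4), so C1/C15 can be carried as one cis-trisubstituted epoxide and C2 as a sulfur-stabilised allyl anion.
- Retrosynthesis: remove PhS from C2; cut the ring bond C1–C2 (epoxide opening); cut C16–C17 (geranyl sulfone plus epoxy triflate); cut C1=C15 (Z-selective olefination); cut C13–C14 (cyanomethylation of ω-brominated farnesol).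
- Forward: (2E,6E)-farnesol is protected, oxidised at its terminal E-methyl group and extended to the C1 aldehyde; Z-olefination, reduction and asymmetric epoxidation give the C16 epoxy alcohol; the geranyl tail is attached through its sulfone, C2 becomes the phenyl sulfide, and the single ring closes in the penultimate step.
- Stereochemistry: C15 and the epoxide carbon C1 come from Sharpless epoxidation (L-(+)-tartrate) of the Z allylic alcohol; the ring closure inverts C1, giving (1R,15S). E olefins come from farnesol and geranyl bromide, the Z olefin from the Still–Gennari reaction.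

Key step: step 14

Remark: atom numbers in the text are those of the target; C17 (step 10) and C2 (step 14) arise as epimer mixtures, which is of no consequence because both centres end as CH2.

**Route**

Step 1
Reactants: 1 (2E,6E)-farnesol
Product: 2 tert-butyl(diphenyl){[(2E,6E)-3,7,11-trimethyldodeca-2,6,10-trien-1-yl]oxy}silane
Conditions: TBDPSCl, imidazole, DMF, 0 °C to rt
Reagents that add atoms: tert-butyl(chloro)diphenylsilane, CC(C)(C)[Si](Cl)(c1ccccc1)c1ccccc1
Why: Standard silylation of a primary allylic alcohol; the silyl ether should survive the oxidations, carbanions and hydride reagents used up to step 12.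

Step 2
Reactants: 2 farnesyl silyl ether
Product: 3 (2E,6E,10E)-12-(tert-butyldiphenylsilyloxy)-2,6,10-trimethyldodeca-2,6,10-trien-1-ol
Conditions: SeO2 (cat.), t-BuOOH, salicylic acid (cat.), CH2Cl2, 0 °C to rt
Reagents that add atoms: tert-butyl hydroperoxide, CC(C)(C)OO
Why: Catalytic SeO2 allylic oxidation (ene reaction, then [2,3]-shift) attacks the most electron-rich terminal olefin at its E-methyl group and gives the E allylic alcohol, while the C3=C4 olefin is deactivated by the allylic silyloxy group.

Step 3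
Reactants: 3 ω-hydroxy silyl ether
Product: 4 tert-butyl{[(2E,6E,10E)-12-bromo-3,7,11-trimethyldodeca-2,6,10-trien-1-yl]oxy}diphenylsilane
Conditions: CBr4, PPh3, CH2Cl2, 0 °C
Reagents that add atoms: carbon tetrabromide, BrC(Br)(Br)Br
Why: Appel bromination of a primary allylic alcohol proceeds by SN2 on the alkoxyphosphonium ion and should keep the position and E geometry of the olefin.

Step 4
Reactants: 4 allylic bromide
Product: 5 (4E,8E,12E)-14-(tert-butyldiphenylsilyloxy)-4,8,12-trimethyltetradeca-4,8,12-trienenitrile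
Conditions: CH3CN, n-BuLi, THF, −78 °C; then 4, −78 to −30 °C
Reagents that add atoms: acetonitrile, CC#N
Why: SN2 alkylation of lithiated acetonitrile (used in excess to suppress double alkylation) by the primary allylic bromide adds the two carbons that become C14 and C1.

Step 5
Reactants: 5 nitrile
Product: 7 (4E,8E,12E)-14-(tert-butyldiphenylsilyloxy)-4,8,12-trimethyltetradeca-4,8,12-trienal, via N-diisobutylalumino imine 6 (not isolated)
Conditions: i-Bu2AlH, CH2Cl2, −78 °C; then H2O, SiO2, rt
Reagents that add atoms: water, O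
Why: Partial reduction of a nitrile by i-Bu2AlH stops at the aluminated imine, which is hydrolysed to the aldehyde on work-up; silyl ether and olefins are inert.

Step 6
Reactants: 7 aldehyde
Product: 8 ethyl (2Z,6E,10E,14E)-16-(tert-butyldiphenylsilyloxy)-2,6,10,14-tetramethylhexadeca-2,6,10,14-tetraenoate
Conditions: (CF3CH2O)2P(O)CH(CH3)CO2Et, KN(SiMe3)2, 18-crown-6, THF, −78 °C
Reagents that add atoms: ethyl 2-[bis(2,2,2-trifluoroethoxy)phosphoryl]propanoate, CCOC(=O)C(C)P(=O)(OCC(F)(F)F)OCC(F)(F)F
Why: Still–Gennari variant of the Horner–Wadsworth–Emmons reaction: the trifluoroethyl phosphonate with a dissociated potassium counter-ion gives the kinetic Z trisubstituted enoate, which places the ester carbon (C16) cis to C14.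

Step 7
Reactants: 8 Z enoate
Product: 9 (2Z,6E,10E,14E)-16-(tert-butyldiphenylsilyloxy)-2,6,10,14-tetramethylhexadeca-2,6,10,14-tetraen-1-ol
Conditions: i-Bu2AlH, CH2Cl2, −78 to 0 °C; then H2O
Reagents that add atoms: none
Why: 1,2-Reduction of the enoate by i-Bu2AlH gives the allylic alcohol without change of olefin geometry.

Step 8
Reactants: 9 Z allylic alcohol
Product: 10 [(2S,3R)-3-[(3E,7E,11E)-13-(tert-butyldiphenylsilyloxy)-3,7,11-trimethyltrideca-3,7,11-trien-1-yl]-2-methyloxiran-2-yl]methanol
Conditions: Ti(Oi-Pr)4 (cat.), L-(+)-diethyl tartrate (cat.), t-BuOOH, 4 Å molecular sieves, CH2Cl2, −20 °C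
Reagents that add atoms: tert-butyl hydroperoxide, CC(C)(C)OO
Why: Sharpless asymmetric epoxidation: the titanium tartrate complex binds the allylic hydroxyl so that only C1=C15 reacts, and the L-(+) ester delivers oxygen to the enantioface that makes the carbinol-bearing olefin carbon (2S), as with geraniol, which on this Z olefin gives the cis epoxide with 15S and 1R.

Step 9
Reactants: 11 geranyl bromide
Product: 12 {[(2E)-3,7-dimethylocta-2,6-dien-1-yl]sulfonyl}benzene (geranyl phenyl sulfone)
Conditions: PhSO2Na, DMF, rt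
Reagents that add atoms: sodium benzenesulfinate, [Na+].[O-]S(=O)c1ccccc1
Why: SN2 displacement of the primary allylic bromide by the sulfur atom of the sulfinate gives the allylic sulfone with the E olefin intact.

Step 10
Reactants: 10 epoxy alcohol; 12 geranyl phenyl sulfone
Product: 15 tert-butyl{[(2E,6E,10E)-13-{(2R,3S)-3-[(3E)-4,8-dimethyl-2-(phenylsulfonyl)nona-3,7-dien-1-yl]-3-methyloxiran-2-yl}-3,7,11-trimethyltrideca-2,6,10-trien-1-yl]oxy}diphenylsilane (C17 epimers), via epoxy triflate 13 (not isolated), via lithiated geranyl phenyl sulfone 14 (not isolated)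
Conditions: Tf2O, 2,6-lutidine, CH2Cl2, −78 °C; crude triflate added to 12, n-BuLi, THF, −78 to −40 °C
Reagents that add atoms: none
Why: Alkylation of an α-sulfonyl allyl carbanion by a primary epoxy triflate: at −78 °C the triflate is displaced far faster than the trisubstituted epoxide is opened, the sulfonyl anion reacts at its α carbon, and C15 and C1 are not touched.

Step 11
Reactants: 15 epoxy sulfone
Product: 16 tert-butyl{[(2E,6E,10E)-13-{(2R,3S)-3-[(3E)-4,8-dimethylnona-3,7-dien-1-yl]-3-methyloxiran-2-yl}-3,7,11-trimethyltrideca-2,6,10-trien-1-yl]oxy}diphenylsilane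
Conditions: Pd(dppp)Cl2 (cat.), LiBHEt3, THF, −20 to 0 °C
Reagents that add atoms: none
Why: Palladium-catalysed hydride reduction of an allylic sulfone: ionisation by zerovalent palladium gives an allylpalladium species whose less substituted terminus C17 takes up hydride, so C18=C19 stays in place and E, and at low temperature this should outpace borohydride attack on the hindered epoxide.

Step 12
Reactants: 16 silyl ether
Product: 17 (2E,6E,10E)-13-{(2R,3S)-3-[(3E)-4,8-dimethylnona-3,7-dien-1-yl]-3-methyloxiran-2-yl}-3,7,11-trimethyltrideca-2,6,10-trien-1-ol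
Conditions: Bu4NF, THF, 0 °C to rt
Reagents that add atoms: none
Why: Fluoride cleaves the Si–O bond; the epoxide and olefins are inert to these conditions.

Step 13
Reactants: 17 epoxy alcohol
Product: 18 {[(2E,6E,10E)-13-{(2R,3S)-3-[(3E)-4,8-dimethylnona-3,7-dien-1-yl]-3-methyloxiran-2-yl}-3,7,11-trimethyltrideca-2,6,10-trien-1-yl]sulfanyl}benzene (C1,C15-epoxy allylic phenyl sulfide)
Conditions: PhSSPh, n-Bu3P, THF, 0 °C to rt
Reagents that add atoms: diphenyl disulfide, c1ccc(SSc2ccccc2)cc1
Why: Phosphine/disulfide thioetherification: the alcohol is activated as an alkoxyphosphonium ion and displaced by thiophenolate at the primary carbon (SN2) under neutral conditions that leave the epoxide closed.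

Step 14
Reactants: 18 epoxy allylic phenyl sulfide
Product: 20 2-(phenylsulfanyl)colleterpenol (C2 epimers; C1 and C15 arranged as in colleterpenol), via α-thioallyllithium 19 (not isolated)
Conditions: n-BuLi, DABCO, THF (high dilution), −78 to −20 °C; then H2O
Reagents that add atoms: none
Why: n-BuLi with DABCO removes an allylic proton next to sulfur at C2, and the thioallyllithium attacks the secondary epoxide carbon C1 from the side opposite the C1–O bond, forming C1–C2 and releasing the C15 alkoxide. The closest known reaction type is the macrocyclisation of ω-epoxy allylic phenyl sulfide carbanions to 14-membered tertiary carbinols of the cembrane class. The ring closes in the 14-exo-tet mode. C1 is set by SN2 inversion at the epoxide carbon, so its relation to C15, which keeps its C–O bond, follows from the cis geometry and absolute configuration of the epoxide; C2 forms as both epimers and is erased in step 15. The step needs attack through the α and not the γ carbon of the allyl anion, at C1 and not C15, and ring closure instead of oligomerisation: sulfur-bound lithium with DABCO favours α attack, C15 is fully substituted and shielded, and high dilution favours the intramolecular path.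

Step 15
Reactants: 20 2-(phenylsulfanyl)colleterpenol
Product: 21 colleterpenol, (2S,5E)-6,10-dimethyl-2-[(1R,3E,7E,11E)-4,8,12-trimethylcyclotetradeca-3,7,11-trien-1-yl]undeca-5,9-dien-2-ol
Conditions: Li, EtNH2, −78 °C; then NH4Cl
Reagents that add atoms: none
Why: Dissolving-metal cleavage of the allylic C–S bond gives an allyl anion that is protonated at the less substituted terminus C2, which keeps C3=C4 trisubstituted and E; isolated olefins and the tertiary alkoxide are not reduced at −78 °C.

**Compound list**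

1 | (2E,6E)-farnesol | CC(C)=CCC/C(C)=C/CC/C(C)=C/CO | starting material
2 | (2E,6E)-farnesyl tert-butyldiphenylsilyl ether | CC(C)=CCC/C(C)=C/CC/C(C)=C/CO[Si](c1ccccc1)(c1ccccc1)C(C)(C)C | intermediate
3 | (2E,6E,10E)-12-(tert-butyldiphenylsilyloxy)-2,6,10-trimethyldodeca-2,6,10-trien-1-ol | OC/C(C)=C/CC/C(C)=C/CC/C(C)=C/CO[Si](c1ccccc1)(c1ccccc1)C(C)(C)C | intermediate
4 | tert-butyl{[(2E,6E,10E)-12-bromo-3,7,11-trimethyldodeca-2,6,10-trien-1-yl]oxy}diphenylsilane | BrC/C(C)=C/CC/C(C)=C/CC/C(C)=C/CO[Si](c1ccccc1)(c1ccccc1)C(C)(C)C | intermediate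
5 | (4E,8E,12E)-14-(tert-butyldiphenylsilyloxy)-4,8,12-trimethyltetradeca-4,8,12-trienenitrile | N#CCC/C(C)=C/CC/C(C)=C/CC/C(C)=C/CO[Si](c1ccccc1)(c1ccccc1)C(C)(C)C | intermediate
6 | N-diisobutylalumino imine of aldehyde 7 | CC(C)C[Al](CC(C)C)N=CCC/C(C)=C/CC/C(C)=C/CC/C(C)=C/CO[Si](c1ccccc1)(c1ccccc1)C(C)(C)C | intermediate (not isolated)
7 | (4E,8E,12E)-14-(tert-butyldiphenylsilyloxy)-4,8,12-trimethyltetradeca-4,8,12-trienal | O=CCC/C(C)=C/CC/C(C)=C/CC/C(C)=C/CO[Si](c1ccccc1)(c1ccccc1)C(C)(C)C | intermediate
8 | ethyl (2Z,6E,10E,14E)-16-(tert-butyldiphenylsilyloxy)-2,6,10,14-tetramethylhexadeca-2,6,10,14-tetraenoate | CCOC(=O)/C(C)=C\CC/C(C)=C/CC/C(C)=C/CC/C(C)=C/CO[Si](c1ccccc1)(c1ccccc1)C(C)(C)C | intermediate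
9 | (2Z,6E,10E,14E)-16-(tert-butyldiphenylsilyloxy)-2,6,10,14-tetramethylhexadeca-2,6,10,14-tetraen-1-ol | OC/C(C)=C\CC/C(C)=C/CC/C(C)=C/CC/C(C)=C/CO[Si](c1ccccc1)(c1ccccc1)C(C)(C)C | intermediate
10 | [(2S,3R)-3-[(3E,7E,11E)-13-(tert-butyldiphenylsilyloxy)-3,7,11-trimethyltrideca-3,7,11-trien-1-yl]-2-methyloxiran-2-yl]methanol | OC[C@]1(C)O[C@@H]1CC/C(C)=C/CC/C(C)=C/CC/C(C)=C/CO[Si](c1ccccc1)(c1ccccc1)C(C)(C)C | intermediate
11 | geranyl bromide, (2E)-1-bromo-3,7-dimethylocta-2,6-diene | CC(C)=CCC/C(C)=C/CBr | starting material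
12 | geranyl phenyl sulfone | CC(C)=CCC/C(C)=C/CS(=O)(=O)c1ccccc1 | intermediate
13 | trifluoromethanesulfonate of epoxy alcohol 10 | FC(F)(F)S(=O)(=O)OC[C@]1(C)O[C@@H]1CC/C(C)=C/CC/C(C)=C/CC/C(C)=C/CO[Si](c1ccccc1)(c1ccccc1)C(C)(C)C | intermediate (not isolated)
14 | α-lithio geranyl phenyl sulfone | CC(C)=CCC/C(C)=C/C([Li])S(=O)(=O)c1ccccc1 | intermediate (not isolated)
15 | C17-phenylsulfonyl epoxy silyl ether (C17 epimers; systematic name in step 10) | CC(C)=CCC/C(C)=C/C(C[C@]1(C)O[C@@H]1CC/C(C)=C/CC/C(C)=C/CC/C(C)=C/CO[Si](c1ccccc1)(c1ccccc1)C(C)(C)C)S(=O)(=O)c1ccccc1 | intermediate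
16 | epoxy silyl ether (systematic name in step 11) | CC(C)=CCC/C(C)=C/CC[C@]1(C)O[C@@H]1CC/C(C)=C/CC/C(C)=C/CC/C(C)=C/CO[Si](c1ccccc1)(c1ccccc1)C(C)(C)C | intermediate
17 | (2E,6E,10E)-13-{(2R,3S)-3-[(3E)-4,8-dimethylnona-3,7-dien-1-yl]-3-methyloxiran-2-yl}-3,7,11-trimethyltrideca-2,6,10-trien-1-ol | CC(C)=CCC/C(C)=C/CC[C@]1(C)O[C@@H]1CC/C(C)=C/CC/C(C)=C/CC/C(C)=C/CO | intermediate
18 | C1,C15-epoxy allylic phenyl sulfide (systematic name in step 13) | CC(C)=CCC/C(C)=C/CC[C@]1(C)O[C@@H]1CC/C(C)=C/CC/C(C)=C/CC/C(C)=C/CSc1ccccc1 | intermediate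
19 | α-thioallyllithium from 18 (lithium on C2) | CC(C)=CCC/C(C)=C/CC[C@]1(C)O[C@@H]1CC/C(C)=C/CC/C(C)=C/CC/C(C)=C/C([Li])Sc1ccccc1 | intermediate (not isolated)
20 | 2-(phenylsulfanyl)colleterpenol (C2 epimers) | CC(C)=CCC/C(C)=C/CC[C@](C)(O)[C@H]1C(Sc2ccccc2)/C=C(\C)CC/C=C(\C)CC/C=C(\C)CC1 | intermediate
21 | colleterpenol | CC(C)=CCC/C(C)=C/CC[C@](C)(O)[C@H]1C/C=C(\C)CC/C=C(\C)CC/C=C(\C)CC1 | target

**Step count and risks**

Total steps: 15. Longest linear sequence: 14 steps (1–8 and 10–15) from (2E,6E)-farnesol; step 9 is a one-step branch.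

Steps most likely to fail:

1. Step 14. The ambident allyl anion may react through its γ carbon, the carbanion may open an epoxide of a second molecule (oligomerisation), or opening of the hindered epoxide may be too slow for the carbanion to survive. Fallback, from 17 to 21: the activating group is changed to a sulfone, whose carbanion can react only at the sulfur-bearing carbon. MsCl, LiCl and 2,4,6-collidine in DMF at 0 °C convert 17 into the allylic chloride F1; PhSO2Na in DMF gives the allylic phenyl sulfone F2. Deprotonation with LiN(i-Pr)2 in THF at high dilution closes the same C1–C2 bond in the same 14-exo-tet sense to give 2-(phenylsulfonyl)colleterpenol F3. Pd(dppp)Cl2/LiBHEt3 then removes the sulfonyl group, hydride going to the secondary terminus C2, and gives 21.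

2. Step 11. Ionisation of the hindered secondary sulfone may be slow, so that hydride opening of the epoxide competes. Fallback, from 15 to 21: the C–S cleavage is postponed until no epoxide is left. Bu4NF converts 15 into the hydroxy sulfone F4, and PhSSPh/n-Bu3P gives the sulfide sulfone F5. With two equivalents of n-BuLi and DABCO at high dilution the more acidic C17–H is lithiated first; this carbanion should be inert, because its nearest epoxide carbon C15 is fully substituted and attack at C1 would need a four-membered endo closure. The second equivalent forms the thioallyl anion, which closes the ring to the macrocyclic carbinol F6. Li in EtNH2 at −78 °C then cleaves the allylic sulfone and the allylic sulfide in one operation to give 21.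

3. Step 10. The epoxy triflate may decompose, or SN2 at the CH2 flanked by the fully substituted epoxide carbon may be slow enough for side reactions of the carbanion to take over. Fallback, from 4 to 16: the two halves are joined at C13–C14 instead. Bromide 4 and PhSO2Na give the ω-sulfone F7. (2Z,6E)-Farnesol F8 is epoxidised with Ti(Oi-Pr)4, D-(−)-diethyl tartrate and t-BuOOH to the (2R,3S)-epoxy alcohol F9, which has the same cis epoxide but the hydroxyl on C14. F9 is converted with Tf2O/2,6-lutidine into the triflate F10, whose CH2 is next to a secondary epoxide carbon. Lithiated F7 is alkylated by F10 to give the C13 sulfone F11, and Pd(dppp)Cl2/LiBHEt3 removes the sulfonyl group to arrive at 16. In this variant both termini of the allyl unit are secondary, so the position of the C11=C12 olefin after reduction would have to be checked.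

Further compounds
F1 | step 14 | allylic chloride from 17 (Cl on C2) | CC(C)=CCC/C(C)=C/CC[C@]1(C)O[C@@H]1CC/C(C)=C/CC/C(C)=C/CC/C(C)=C/CCl
F2 | step 14 | C1,C15-epoxy allylic phenyl sulfone | CC(C)=CCC/C(C)=C/CC[C@]1(C)O[C@@H]1CC/C(C)=C/CC/C(C)=C/CC/C(C)=C/CS(=O)(=O)c1ccccc1
F3 | step 14 | 2-(phenylsulfonyl)colleterpenol (C2 epimers) | CC(C)=CCC/C(C)=C/CC[C@](C)(O)[C@H]1C(S(=O)(=O)c2ccccc2)/C=C(\C)CC/C=C(\C)CC/C=C(\C)CC1
F4 | step 11 | C17-phenylsulfonyl epoxy alcohol (desilylated 15) | CC(C)=CCC/C(C)=C/C(C[C@]1(C)O[C@@H]1CC/C(C)=C/CC/C(C)=C/CC/C(C)=C/CO)S(=O)(=O)c1ccccc1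
F5 | step 11 | C17-phenylsulfonyl epoxy allylic phenyl sulfide | CC(C)=CCC/C(C)=C/C(C[C@]1(C)O[C@@H]1CC/C(C)=C/CC/C(C)=C/CC/C(C)=C/CSc1ccccc1)S(=O)(=O)c1ccccc1
F6 | step 11 | 17-(phenylsulfonyl)-2-(phenylsulfanyl)colleterpenol (C2 and C17 epimers) | CC(C)=CCC/C(C)=C/C(C[C@](C)(O)[C@H]1C(Sc2ccccc2)/C=C(\C)CC/C=C(\C)CC/C=C(\C)CC1)S(=O)(=O)c1ccccc1
F7 | step 10 | ω-phenylsulfonyl farnesyl silyl ether (sulfone on C13) | O=S(=O)(C/C(C)=C/CC/C(C)=C/CC/C(C)=C/CO[Si](c1ccccc1)(c1ccccc1)C(C)(C)C)c1ccccc1
F8 | step 10 | (2Z,6E)-farnesol | CC(C)=CCC/C(C)=C/CC/C(C)=C\CO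
F9 | step 10 | [(2R,3S)-3-[(3E)-4,8-dimethylnona-3,7-dien-1-yl]-3-methyloxiran-2-yl]methanol | CC(C)=CCC/C(C)=C/CC[C@]1(C)O[C@@H]1CO
F10 | step 10 | trifluoromethanesulfonate of F9 | CC(C)=CCC/C(C)=C/CC[C@]1(C)O[C@@H]1COS(=O)(=O)C(F)(F)F
F11 | step 10 | C13-phenylsulfonyl epoxy silyl ether (C13 epimers) | CC(C)=CCC/C(C)=C/CC[C@]1(C)O[C@@H]1CC(S(=O)(=O)c1ccccc1)/C(C)=C/CC/C(C)=C/CC/C(C)=C/CO[Si](c1ccccc1)(c1ccccc1)C(C)(C)C
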